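**Strategy.** The isoflavone is cut through ring C at three bonds: C3–C4, C2–O1 and O1–C8a. Ring A has O1 on C8a ortho to the C4 carbonyl, with its other oxygens (on C5, C7) meta to C8a, so a fluorine on C8a first steers both metalations (to C8, then C4a) and later leaves in an SNAr. In one operation an aroyl chloride acylates a β-aminostyrene at carbon, water replaces the amine, and the resulting enolate oxygen displaces fluoride to close the pyranone. The precursors are a 2-fluoro-3-prenyl-4,6-bis(silyloxy)benzoyl chloride and the morpholine enamine of a MOM-protected chromenylacetaldehyde.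

Key step: step 10

Remarks on the chemistry:
- The target is achiral; isoflavone numbering is used for rings A and C, chromene numbering for the ring-B unit.
- On 2,4-dihydroxybenzaldehyde the MOM group must go on O4 before the propargyl ether is made on O2. The reverse order would place the aldehyde at C6 of the chromene instead of C8.
- In the key step the vinylogous amide is hydrolysed in dilute acid and the ring is closed with dry carbonate. Aryl silyl ethers ortho/para to a ketone are labile to aqueous carbonate and to soluble fluoride, and a ring-A phenoxide would shut down the SNAr.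
- Paraformaldehyde is written as its monomer unit.

**Step 1**
Reactants: 1 5-fluororesorcinol
Product: 2 1-fluoro-3,5-bis(triisopropylsilyloxy)benzene
Conditions: TIPSCl (2.4 equiv), imidazole, DMF, rt
Reagents that add atoms: triisopropylsilyl chloride, CC(C)[Si](Cl)(C(C)C)C(C)C
Why: Imidazole-promoted O-silylation of both phenols; the bulky, non-coordinating silyl ethers later shield the carbon between them.

**Step 2**
Reactants: 2 1-fluoro-3,5-bis(triisopropylsilyloxy)benzene; 3 prenyl bromide
Product: 6 1-fluoro-2-(3-methylbut-2-en-1-yl)-3,5-bis(triisopropylsilyloxy)benzene, via aryllithium 4 (not isolated), via arylcopper 5 (not isolated)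
Conditions: s-BuLi, THF, −78 °C; CuBr·SMe2, −78 °C; 3, −78 → 0 °C
Reagents that add atoms: none
Why: Directed ortho-metalation followed by copper-mediated allylic substitution: fluorine acidifies its ortho C–H while the silyl ethers shield the carbon between them, transmetalation to copper stops loss of LiF, and the hindered arylcopper should attack prenyl bromide at its primary carbon to give the linear prenyl group.

**Step 3**
Reactants: 6 1-fluoro-2-(3-methylbut-2-en-1-yl)-3,5-bis(triisopropylsilyloxy)benzene
Product: 8 2-fluoro-3-(3-methylbut-2-en-1-yl)-4,6-bis(triisopropylsilyloxy)benzoic acid, via aryllithium 7 (not isolated)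
Conditions: s-BuLi, THF, −78 °C; CO2 (dry gas), −78 °C → rt; cold 0.5 M aq. HCl work-up
Reagents that add atoms: carbon dioxide, O=C=O
Why: Second fluorine-directed ortho-lithiation at the only C–H left next to fluorine (the other ring C–H lies between two silyl ethers), then carboxylation of the aryllithium at −78 °C, below the temperature at which LiF is lost.

**Step 4**
Reactants: 8 2-fluoro-3-(3-methylbut-2-en-1-yl)-4,6-bis(triisopropylsilyloxy)benzoic acid
Product: 9 2-fluoro-3-(3-methylbut-2-en-1-yl)-4,6-bis(triisopropylsilyloxy)benzoyl chloride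
Conditions: 1-chloro-N,N,2-trimethylprop-1-en-1-amine, CH2Cl2, 0 °C → rt; concentrated, used crude
Reagents that add atoms: 1-chloro-N,N,2-trimethylprop-1-en-1-amine, CC(C)=C(Cl)N(C)C
Why: Acid chloride formation with an α-chloroenamine under neutral conditions, so no HCl is present to add to the prenyl alkene or to strip the silyl ethers.

**Step 5**
Reactants: 10 2,4-dihydroxybenzaldehyde
Product: 11 2-hydroxy-4-(methoxymethoxy)benzaldehyde
Conditions: MOMCl (1.05 equiv), K2CO3, acetone, 0 °C → rt
Reagents that add atoms: chloromethyl methyl ether, COCCl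
Why: Williamson-type O-alkylation selective for the 4-OH, because the 2-OH is held in a hydrogen bond to the aldehyde and is less acidic and less nucleophilic.

**Step 6**
Reactants: 11 2-hydroxy-4-(methoxymethoxy)benzaldehyde; 12 3-chloro-3-methylbut-1-yne
Product: 13 4-(methoxymethoxy)-2-[(2-methylbut-3-yn-2-yl)oxy]benzaldehyde
Conditions: DBU, CuCl2·2H2O (cat.), MeCN, 0 °C → rt
Reagents that add atoms: none
Why: Copper-catalysed propargylic etherification of the phenoxide by the tertiary propargylic chloride; the only free hydroxyl is the one at C2.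

**Step 7**
Reactants: 13 4-(methoxymethoxy)-2-[(2-methylbut-3-yn-2-yl)oxy]benzaldehyde
Product: 14 5-(methoxymethoxy)-2,2-dimethyl-2H-chromene-8-carbaldehyde
Conditions: o-xylene, reflux (144 °C), N2
Reagents that add atoms: none
Why: Aromatic propargyl Claisen rearrangement to the only free ortho carbon (C3; C1 carries the formyl group), then enolisation, 1,5-hydrogen shift and oxa-6π-electrocyclisation give the chromene with the aldehyde at C8 and the MOM ether at C5.

**Step 8**
Reactants: 15 diphenylphosphine oxide; 16 paraformaldehyde; 17 morpholine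
Product: 18 4-[(diphenylphosphoryl)methyl]morpholine
Conditions: toluene, 90 °C, 4 Å MS
Reagents that add atoms: none
Why: Kabachnik–Fields (phospha-Mannich) condensation, in which the iminium ion from morpholine and formaldehyde is trapped by the P–H compound.

**Step 9**
Reactants: 18 4-[(diphenylphosphoryl)methyl]morpholine; 14 5-(methoxymethoxy)-2,2-dimethyl-2H-chromene-8-carbaldehyde
Product: 21 4-[(E)-2-[5-(methoxymethoxy)-2,2-dimethyl-2H-chromen-8-yl]ethenyl]morpholine, via lithiated phosphine oxide 19 (not isolated), via lithium alkoxide adduct 20 (not isolated)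
Conditions: n-BuLi, THF, −78 → 0 °C; 14, −78 °C → rt; KOtBu, THF, 0 °C → rt; cold basic extraction, used crude
Reagents that add atoms: none
Why: Horner–Wittig olefination with an α-amino phosphine oxide carbanion: addition to the aldehyde and potassium-alkoxide-driven syn-elimination of diphenylphosphinate should give mainly the (E)-enamine directly (either geometry is acylated alike), without acid and without a free arylacetaldehyde.

**Step 10**
Reactants: 9 2-fluoro-3-(3-methylbut-2-en-1-yl)-4,6-bis(triisopropylsilyloxy)benzoyl chloride; 21 4-[(E)-2-[5-(methoxymethoxy)-2,2-dimethyl-2H-chromen-8-yl]ethenyl]morpholine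
Product: 24 3-[5-(methoxymethoxy)-2,2-dimethyl-2H-chromen-8-yl]-8-(3-methylbut-2-en-1-yl)-5,7-bis(triisopropylsilyloxy)-4H-chromen-4-one, via enaminone 22 (not isolated), via hydroxymethylene ketone 23 (not isolated)
Conditions: (a) Et3N, CH2Cl2, 0 → 40 °C; (b) 0.5 M aq. HCl, THF, rt; (c) K2CO3 (anhydrous), MeCN, 70 °C; crude material carried through
Reagents that add atoms: water, O
Why: The enamine β-carbon attacks the aroyl chloride (Stork enamine acylation; the donor-rich, di-ortho-substituted chloride reacts through an acylium-like transition state) and Et3N removes the proton to give vinylogous amide 22, forming C3–C4. Dilute acid then exchanges morpholine for water at C2 (C2–O1) without touching the silyl ethers or the MOM acetal, and carbonate converts enol 23 into the chelated (Z)-enolate, whose oxygen adds to C8a and expels fluoride through a Meisenheimer intermediate stabilised by the C4 carbonyl (O1–C8a). The closest known reaction type is the Grohe-type cycloacylation of enamines with 2-halobenzoyl chlorides followed by intramolecular SNAr, as used for 4-quinolones and chromones. Ring C closes in a six-membered 6-endo-trig addition–elimination, counting C8a=C4a–C4=O as a vinylogous acyl fluoride; no stereocentre is formed. The step needs C- over N-acylation and ring closure before any silyl ether is lost: the aryl-conjugated enamine is a soft carbon nucleophile, fluorine is the only leaving group ortho to the carbonyl, and the silyloxy groups on C5 and C7 are meta to C8a and stay neutral because no hydroxide is present and the fluoride set free drops out of MeCN as KF.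

**Step 11**
Reactants: 24 3-[5-(methoxymethoxy)-2,2-dimethyl-2H-chromen-8-yl]-8-(3-methylbut-2-en-1-yl)-5,7-bis(triisopropylsilyloxy)-4H-chromen-4-one
Product: 25 3-(5-hydroxy-2,2-dimethyl-2H-chromen-8-yl)-8-(3-methylbut-2-en-1-yl)-5,7-bis(triisopropylsilyloxy)-4H-chromen-4-one
Conditions: 2 M aq. HCl, MeOH–THF, 45 °C
Reagents that add atoms: none
Why: Acid-catalysed acetal cleavage (MOM removal) run while the acid-stable aryl silyl ethers are still in place, so the C7 oxygen next to the prenyl group stays capped and cannot cyclise onto the alkene to a chromane.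

**Step 12**
Reactants: 25 3-(5-hydroxy-2,2-dimethyl-2H-chromen-8-yl)-8-(3-methylbut-2-en-1-yl)-5,7-bis(triisopropylsilyloxy)-4H-chromen-4-one
Product: 26 5,7-dihydroxy-3-(5-hydroxy-2,2-dimethyl-2H-chromen-8-yl)-8-(3-methylbut-2-en-1-yl)-4H-chromen-4-one
Conditions: TBAF, AcOH, THF, 0 °C
Reagents that add atoms: none
Why: Fluoride-mediated cleavage of both aryl silyl ethers, buffered with acetic acid so that the phenoxides are protonated as they form and the pyranone is not exposed to strong base.

**Compound list**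
1 | 5-fluororesorcinol | Oc1cc(O)cc(F)c1 | starting material
2 | 1-fluoro-3,5-bis(triisopropylsilyloxy)benzene | Fc1cc(O[Si](C(C)C)(C(C)C)C(C)C)cc(O[Si](C(C)C)(C(C)C)C(C)C)c1 | intermediate
3 | prenyl bromide (1-bromo-3-methylbut-2-ene) | CC(C)=CCBr | starting material
4 | 2-fluoro-4,6-bis(triisopropylsilyloxy)phenyllithium | [Li]c1c(F)cc(O[Si](C(C)C)(C(C)C)C(C)C)cc1O[Si](C(C)C)(C(C)C)C(C)C | intermediate (not isolated)
5 | [2-fluoro-4,6-bis(triisopropylsilyloxy)phenyl]copper | [Cu]c1c(F)cc(O[Si](C(C)C)(C(C)C)C(C)C)cc1O[Si](C(C)C)(C(C)C)C(C)C | intermediate (not isolated)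
6 | 1-fluoro-2-(3-methylbut-2-en-1-yl)-3,5-bis(triisopropylsilyloxy)benzene | CC(C)=CCc1c(F)cc(O[Si](C(C)C)(C(C)C)C(C)C)cc1O[Si](C(C)C)(C(C)C)C(C)C | intermediate
7 | 2-fluoro-3-(3-methylbut-2-en-1-yl)-4,6-bis(triisopropylsilyloxy)phenyllithium | CC(C)=CCc1c(F)c([Li])c(O[Si](C(C)C)(C(C)C)C(C)C)cc1O[Si](C(C)C)(C(C)C)C(C)C | intermediate (not isolated)
8 | 2-fluoro-3-(3-methylbut-2-en-1-yl)-4,6-bis(triisopropylsilyloxy)benzoic acid | CC(C)=CCc1c(F)c(C(=O)O)c(O[Si](C(C)C)(C(C)C)C(C)C)cc1O[Si](C(C)C)(C(C)C)C(C)C | intermediate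
9 | 2-fluoro-3-(3-methylbut-2-en-1-yl)-4,6-bis(triisopropylsilyloxy)benzoyl chloride | CC(C)=CCc1c(F)c(C(=O)Cl)c(O[Si](C(C)C)(C(C)C)C(C)C)cc1O[Si](C(C)C)(C(C)C)C(C)C | intermediate
10 | 2,4-dihydroxybenzaldehyde | O=Cc1ccc(O)cc1O | starting material
11 | 2-hydroxy-4-(methoxymethoxy)benzaldehyde | COCOc1ccc(C=O)c(O)c1 | intermediate
12 | 3-chloro-3-methylbut-1-yne | C#CC(C)(C)Cl | starting material
13 | 4-(methoxymethoxy)-2-[(2-methylbut-3-yn-2-yl)oxy]benzaldehyde | COCOc1ccc(C=O)c(OC(C)(C)C#C)c1 | intermediate
14 | 5-(methoxymethoxy)-2,2-dimethyl-2H-chromene-8-carbaldehyde | COCOc1ccc(C=O)c2c1C=CC(C)(C)O2 | intermediate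
15 | diphenylphosphine oxide | O=[PH](c1ccccc1)c1ccccc1 | starting material
16 | paraformaldehyde (formaldehyde unit) | C=O | starting material
17 | morpholine | C1COCCN1 | starting material
18 | 4-[(diphenylphosphoryl)methyl]morpholine | O=P(CN1CCOCC1)(c1ccccc1)c1ccccc1 | intermediate
19 | [(diphenylphosphoryl)(morpholin-4-yl)methyl]lithium | [Li]C(N1CCOCC1)P(=O)(c1ccccc1)c1ccccc1 | intermediate (not isolated)
20 | lithium 2-(diphenylphosphoryl)-1-[5-(methoxymethoxy)-2,2-dimethyl-2H-chromen-8-yl]-2-(morpholin-4-yl)ethan-1-olate (racemic mixture of both diastereomers) | [Li]OC(c1ccc(OCOC)c2c1OC(C)(C)C=C2)C(N1CCOCC1)P(=O)(c1ccccc1)c1ccccc1 | intermediate (not isolated)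
21 | 4-[(E)-2-[5-(methoxymethoxy)-2,2-dimethyl-2H-chromen-8-yl]ethenyl]morpholine | COCOc1ccc(/C=C/N2CCOCC2)c2c1C=CC(C)(C)O2 | intermediate
22 | 1-[2-fluoro-3-(3-methylbut-2-en-1-yl)-4,6-bis(triisopropylsilyloxy)phenyl]-2-[5-(methoxymethoxy)-2,2-dimethyl-2H-chromen-8-yl]-3-(morpholin-4-yl)prop-2-en-1-one (alkene geometry not fixed) | CC(C)=CCc1c(F)c(C(=O)C(=CN2CCOCC2)c2ccc(OCOC)c3c2OC(C)(C)C=C3)c(O[Si](C(C)C)(C(C)C)C(C)C)cc1O[Si](C(C)C)(C(C)C)C(C)C | intermediate (not isolated)
23 | 1-[2-fluoro-3-(3-methylbut-2-en-1-yl)-4,6-bis(triisopropylsilyloxy)phenyl]-3-hydroxy-2-[5-(methoxymethoxy)-2,2-dimethyl-2H-chromen-8-yl]prop-2-en-1-one (enol form of the β-ketoaldehyde, tautomers interconvert) | CC(C)=CCc1c(F)c(C(=O)C(=CO)c2ccc(OCOC)c3c2OC(C)(C)C=C3)c(O[Si](C(C)C)(C(C)C)C(C)C)cc1O[Si](C(C)C)(C(C)C)C(C)C | intermediate (not isolated)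
24 | 3-[5-(methoxymethoxy)-2,2-dimethyl-2H-chromen-8-yl]-8-(3-methylbut-2-en-1-yl)-5,7-bis(triisopropylsilyloxy)-4H-chromen-4-one | CC(C)=CCc1c(O[Si](C(C)C)(C(C)C)C(C)C)cc(O[Si](C(C)C)(C(C)C)C(C)C)c2c(=O)c(-c3ccc(OCOC)c4c3OC(C)(C)C=C4)coc12 | intermediate
25 | 3-(5-hydroxy-2,2-dimethyl-2H-chromen-8-yl)-8-(3-methylbut-2-en-1-yl)-5,7-bis(triisopropylsilyloxy)-4H-chromen-4-one | CC(C)=CCc1c(O[Si](C(C)C)(C(C)C)C(C)C)cc(O[Si](C(C)C)(C(C)C)C(C)C)c2c(=O)c(-c3ccc(O)c4c3OC(C)(C)C=C4)coc12 | intermediate
26 | 5,7-dihydroxy-3-(5-hydroxy-2,2-dimethyl-2H-chromen-8-yl)-8-(3-methylbut-2-en-1-yl)-4H-chromen-4-one | CC(C)=CCc1c(O)cc(O)c2c(=O)c(-c3ccc(O)c4c3OC(C)(C)C=C4)coc12 | target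

**Step count.** Total: 12 steps. Longest linear sequence: 7 steps (5, 6, 7, 9, 10, 11, 12 from 2,4-dihydroxybenzaldehyde; the ring-A branch 1, 2, 3, 4, 10, 11, 12 is equally long).

**Steps most likely to fail**

Step 10. C-acylation of the conjugated enamine by the di-ortho-substituted, donor-rich aroyl chloride may be too slow, so that N-acylation and breakdown of the enamine take over. The fallback sets out from 6 and 21 and comes back at 23. Enamine 21 is hydrolysed on wet silica gel to 2-[5-(methoxymethoxy)-2,2-dimethyl-2H-chromen-8-yl]acetaldehyde F1. Compound 6 is lithiated as in step 3 and aryllithium 7 is transmetalated with anhydrous CeCl3 (THF, −78 °C) to the aryl cerium dichloride F2, which should add to the enolisable aldehyde F1 without deprotonating it and give the secondary alcohol F3. Dess–Martin periodinane oxidises this to the deoxybenzoin F4. Me2NCH(OMe)2 (toluene, 90 °C) condenses at the benzylic CH2 to the dimethylamino enaminone F5, and dilute HCl in THF converts it into 23, which is closed with K2CO3 in MeCN as in step 10.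

Step 2. Deprotonation at the carbon flanked by fluorine and a bulky silyl ether may be slow or incomplete, and the ortho-fluoro aryllithium may lose LiF before it is trapped. The fallback sets out from 2 and comes back at 4. NBS in MeCN at 0 °C should brominate 2 at the same carbon (ortho/para to both oxygens, while the carbon between the two silyl ethers is shielded) to give 2-bromo-1-fluoro-3,5-bis(triisopropylsilyloxy)benzene F6. Bromine–lithium exchange with n-BuLi in THF at −78 °C is fast and site-specific and gives aryllithium 4, which continues through copper and prenyl bromide as in step 2.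

Step 9. The adduct of the phosphine oxide anion may revert or eliminate incompletely, and the enamine may hydrolyse during isolation. The fallback sets out from 14 and comes back at 21. Wittig reaction with Ph3P=CHOMe (from MeOCH2PPh3Cl and KOtBu, THF, 0 °C) gives the enol ether 8-(2-methoxyethenyl)-5-(methoxymethoxy)-2,2-dimethyl-2H-chromene F7 as an E/Z mixture. Brief hydrolysis with 1 M aq. HCl in THF at rt gives the arylacetaldehyde F1, the same compound as in the fallback for step 10. Condensation with morpholine over 4 Å molecular sieves in toluene gives 21, used as a solution.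

**Further compounds**
F1 | step 10 | 2-[5-(methoxymethoxy)-2,2-dimethyl-2H-chromen-8-yl]acetaldehyde | COCOc1ccc(CC=O)c2c1C=CC(C)(C)O2
F2 | step 10 | dichloro[2-fluoro-3-(3-methylbut-2-en-1-yl)-4,6-bis(triisopropylsilyloxy)phenyl]cerium | CC(C)=CCc1c(F)c([Ce](Cl)Cl)c(O[Si](C(C)C)(C(C)C)C(C)C)cc1O[Si](C(C)C)(C(C)C)C(C)C
F3 | step 10 | 1-[2-fluoro-3-(3-methylbut-2-en-1-yl)-4,6-bis(triisopropylsilyloxy)phenyl]-2-[5-(methoxymethoxy)-2,2-dimethyl-2H-chromen-8-yl]ethan-1-ol (racemic) | CC(C)=CCc1c(F)c(C(O)Cc2ccc(OCOC)c3c2OC(C)(C)C=C3)c(O[Si](C(C)C)(C(C)C)C(C)C)cc1O[Si](C(C)C)(C(C)C)C(C)C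
F4 | step 10 | 1-[2-fluoro-3-(3-methylbut-2-en-1-yl)-4,6-bis(triisopropylsilyloxy)phenyl]-2-[5-(methoxymethoxy)-2,2-dimethyl-2H-chromen-8-yl]ethan-1-one | CC(C)=CCc1c(F)c(C(=O)Cc2ccc(OCOC)c3c2OC(C)(C)C=C3)c(O[Si](C(C)C)(C(C)C)C(C)C)cc1O[Si](C(C)C)(C(C)C)C(C)C
F5 | step 10 | 3-(dimethylamino)-1-[2-fluoro-3-(3-methylbut-2-en-1-yl)-4,6-bis(triisopropylsilyloxy)phenyl]-2-[5-(methoxymethoxy)-2,2-dimethyl-2H-chromen-8-yl]prop-2-en-1-one (alkene geometry not fixed) | CC(C)=CCc1c(F)c(C(=O)C(=CN(C)C)c2ccc(OCOC)c3c2OC(C)(C)C=C3)c(O[Si](C(C)C)(C(C)C)C(C)C)cc1O[Si](C(C)C)(C(C)C)C(C)C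
F6 | step 2 | 2-bromo-1-fluoro-3,5-bis(triisopropylsilyloxy)benzene | Brc1c(F)cc(O[Si](C(C)C)(C(C)C)C(C)C)cc1O[Si](C(C)C)(C(C)C)C(C)C
F7 | step 9 | 8-(2-methoxyethenyl)-5-(methoxymethoxy)-2,2-dimethyl-2H-chromene (E/Z mixture) | COCOc1ccc(C=COC)c2c1C=CC(C)(C)O2
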